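The route rests on cutting the C9–C10 bond (chain numbered from the angelate-bearing CH2, ring atoms primed), the CH2–CH= link between the acetoxy carbinol C8 and the exocyclic alkene on C3′ of the oxolan-2-one. The key step exploits the homoallylic array O–C8–C9–C10=C3′: C8–O and C9 are read as an opened terminal oxirane, and C10≡C3′ as an alkyne that later becomes the (E)-alkylidene lactone by syn-hydrocarbonylation. A lithium acetylide made from D-erythronolactone, carrying C4′/C5′ as a cis-acetonide, opens a nerol-derived (R)-alkenyl oxirane at its CH2 terminus; strain release drives the coupling, C8 keeps its configuration, and the alkoxide is acetylated in the same flask.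

Key step: step 10

Remark: the (R,R)-cobalt salen catalyst is assumed to hydrolyse the (S)-enantiomer of the alkenyl oxirane, as it does with simple terminal alkyl oxiranes. Locants in compound names are those of each compound; C1–C10 and C2′–C5′ refer to the target.

Step 1
Reactants: 1 nerol, (2Z)-3,7-dimethylocta-2,6-dien-1-ol
Product: 2 neryl TBS ether, tert-butyl{[(2Z)-3,7-dimethylocta-2,6-dien-1-yl]oxy}dimethylsilane
Conditions: TBSCl, imidazole, CH2Cl2, 0 °C → rt
Reagents that add atoms: tert-butyldimethylsilyl chloride CC(C)(C)[Si](C)(C)Cl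
Why: Imidazole-promoted silylation of the primary allylic alcohol masks O1 so that the later ylide and organolithium steps meet neither a free hydroxyl nor an ester.

Step 2
Reactants: 2 neryl TBS ether
Product: 3 (2E,6Z)-8-[(tert-butyldimethylsilyl)oxy]-2,6-dimethylocta-2,6-dien-1-ol
Conditions: SeO2 (cat.), t-BuOOH, salicylic acid (cat.), CH2Cl2, rt
Reagents that add atoms: tert-butyl hydroperoxide CC(C)(C)OO (oxygen relayed by catalytic selenium dioxide O=[Se]=O)
Why: The SeO2/t-BuOOH allylic oxidation (Riley type, ene reaction then [2,3]-shift) should hydroxylate the (E)-methyl group of the electron-rich terminal isopropylidene unit to give the 2E alcohol, the alkene next to the silyloxymethyl group reacting more slowly, and any over-oxidised enal 4 is carried forward.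

Step 3
Reactants: 3 (2E,6Z)-allylic alcohol
Product: 4 (2E,6Z)-8-[(tert-butyldimethylsilyl)oxy]-2,6-dimethylocta-2,6-dienal
Conditions: MnO2, CH2Cl2, rt
Reagents that add atoms: none
Why: MnO2 oxidises allylic alcohols chemoselectively to enals without touching the silyl ether or the alkene geometry and converges the alcohol/enal mixture of step 2 on 4.

Step 4
Reactants: 4 (2E,6Z)-enal
Product: 5 racemic tert-butyl{[(2Z,6E)-3,7-dimethyl-7-(oxiran-2-yl)hepta-2,6-dien-1-yl]oxy}dimethylsilane
Conditions: Me3S+ I−, n-BuLi, THF, −10 °C → rt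
Reagents that add atoms: trimethylsulfonium iodide C[S+](C)C.[I-]
Why: Corey–Chaykovsky epoxidation, in which dimethylsulfonium methylide adds 1,2 to the enal carbonyl and the betaine closes to the terminal alkenyl oxirane (racemic, no facial control needed here).

Step 5
Reactants: 5 racemic alkenyl oxirane
Product: 6 tert-butyl({(2Z,6E)-3,7-dimethyl-7-[(2R)-oxiran-2-yl]hepta-2,6-dien-1-yl}oxy)dimethylsilane
Conditions: (R,R)-(salen)Co(III)OAc (1 mol %), H2O (0.55 equiv), THF, 0 °C → rt
Reagents that add atoms: none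
Why: Jacobsen hydrolytic kinetic resolution, in which the catalyst hydrolyses the (S)-oxirane and leaves the (R)-oxirane, so the future C8 stereocentre is fixed by catalyst control.

Step 6
Reactants: 7 (−)-2,3-O-isopropylidene-D-erythronolactone, (3aR,6aR)-2,2-dimethyldihydrofuro[3,4-d][1,3]dioxol-4(3aH)-one
Product: 8 2,3-O-isopropylidene-D-erythrose (lactol, anomeric mixture), (3aR,6aR)-2,2-dimethyltetrahydrofuro[3,4-d][1,3]dioxol-4-ol
Conditions: DIBAL-H (1.1 equiv), CH2Cl2, −78 °C
Reagents that add atoms: none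
Why: Half-reduction of the lactone stops at the tetrahedral aluminate at −78 °C and gives the lactol on work-up, both stereocentres coming unchanged from the chiral pool.

Step 7
Reactants: 8 2,3-O-isopropylidene-D-erythrose
Product: 9 [(4R,5S)-5-ethynyl-2,2-dimethyl-1,3-dioxolan-4-yl]methanol
Conditions: dimethyl (1-diazo-2-oxopropyl)phosphonate, K2CO3, MeOH, 0 °C → rt
Reagents that add atoms: dimethyl (1-diazo-2-oxopropyl)phosphonate CC(=O)C(=[N+]=[N-])P(=O)(OC)OC
Why: Ohira–Bestmann (Seyferth–Gilbert) homologation of the open-chain aldehyde tautomer of the lactol turns sugar C1 into a terminal alkyne and frees the primary hydroxyl, and the mild carbonate base is expected to leave the cis-acetonide intact.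

Step 8
Reactants: 9 ethynyl dioxolane methanol
Product: 10 (4S,5S)-5-ethynyl-2,2-dimethyl-1,3-dioxolane-4-carbaldehyde
Conditions: Dess–Martin periodinane, CH2Cl2, 0 °C → rt
Reagents that add atoms: none
Why: Dess–Martin oxidation gives the α-alkoxy aldehyde under non-basic conditions that avoid epimerisation to the trans-dioxolane.

Step 9
Reactants: 10 ethynyl dioxolane carbaldehyde
Product: 11 (4S,5R)-4-ethynyl-2,2-dimethyl-5-(2-methylprop-1-en-1-yl)-1,3-dioxolane
Conditions: i-PrPPh3+ I−, n-BuLi, THF, −78 → 0 °C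
Reagents that add atoms: isopropyltriphenylphosphonium iodide CC(C)[P+](c1ccccc1)(c1ccccc1)c1ccccc1.[I-]
Why: Wittig olefination with the non-stabilised isopropylidene ylide installs the 2-methylprop-1-enyl group (no E/Z issue at the gem-dimethyl terminus) faster than the aldehyde enolises, and the ylide is not basic enough to deprotonate the alkyne.

Step 10
Reactants: 11 (4S,5R)-alkyne acetonide; 6 (R)-alkenyl oxirane
Product: 14 (4S,5E,9Z)-11-[(tert-butyldimethylsilyl)oxy]-1-[(4S,5R)-2,2-dimethyl-5-(2-methylprop-1-en-1-yl)-1,3-dioxolan-4-yl]-5,9-dimethylundeca-5,9-dien-1-yn-4-yl acetate, via lithium acetylide 12 (not isolated), via lithium alkoxide 13 (not isolated)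
Conditions: 11, n-BuLi, THF, −78 °C; 6, DMPU, −20 → 40 °C; Ac2O, 0 °C
Reagents that add atoms: acetic anhydride CC(=O)OC(C)=O
Why: n-BuLi deprotonates alkyne 11 to acetylide 12, which opens oxirane 6 by SN2 attack at its unsubstituted CH2 carbon, forming the C9–C10 bond with release of the three-ring strain (about 27 kcal/mol), and the lithium alkoxide 13 so formed is O-acetylated in the same flask. The closest known reaction type is the alkynylation of terminal epoxides with lithium acetylides in a dipolar aprotic co-solvent followed by acylation of the alkoxide. No ring is closed. No new stereocentre is formed: C8 is not the carbon attacked and keeps the configuration set in the resolution (the (R)-oxirane becomes 8S in target numbering), and the two dioxolane centres are remote from the reacting carbon. The step needs attack at the CH2 terminus instead of the allylic oxirane carbon or SN2′ attack at the alkene: without a Lewis acid the transition state stays SN2-like and sterically governed, the allylic carbon is screened by the methyl-bearing alkene carbon next to it, and a copper-free acetylide has no SN2′ channel. No ester is present at this stage (O1 is a silyl ether), so the acetylide meets no competing electrophile until acetic anhydride is added.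

Step 11
Reactants: 14 coupled enyne acetate
Product: 15 (2Z,6E,8S,12S,13R)-1,12,13-trihydroxy-3,7,15-trimethylhexadeca-2,6,14-trien-10-yn-8-yl acetate
Conditions: AcOH–H2O–THF (3:1:1), 45 °C
Reagents that add atoms: none
Why: Mild aqueous acid hydrolyses the acetonide and the primary allylic TBS ether in one operation while the secondary acetate survives, unveiling the C13 hydroxyl needed for lactonisation.

Step 12
Reactants: 15 enyne triol acetate
Product: 16 (3S,4E,8Z)-10-hydroxy-1-[(3E,4S,5R)-4-hydroxy-5-(2-methylprop-1-en-1-yl)-2-oxooxolan-3-ylidene]-4,8-dimethyldeca-4,8-dien-3-yl acetate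
Conditions: [Pd(PPh3)2(MeCN)2](BF4)2 (5 mol %), CO (20 bar), MeCN, 50 °C
Reagents that add atoms: carbon monoxide [C-]#[O+]
Why: Pd-catalysed cyclocarbonylation of a homopropargylic alcohol, in which syn addition of Pd–H and CO across the alkyne places the acyl group on C11 cis to the new vinylic hydrogen and only this acylpalladium can be trapped by the C13 hydroxyl (5-exo lactonisation), so the (E)-alkylidene γ-lactone should form with the C12/C13 centres untouched (trans 4′-hydroxy/5′-alkenyl).

Step 13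
Reactants: 16 hydroxy lactone with free C1–OH; 17 angelic acid, (2Z)-2-methylbut-2-enoic acid
Product: 18 (2Z,6E,8S)-8-(acetyloxy)-10-[(3E,4S,5R)-4-hydroxy-5-(2-methylprop-1-en-1-yl)-2-oxooxolan-3-ylidene]-3,7-dimethyldeca-2,6-dien-1-yl (2Z)-2-methylbut-2-enoate
Conditions: PPh3, DIAD, THF, 0 °C
Reagents that add atoms: none
Why: Mitsunobu esterification, in which the primary allylic alcohol is activated far faster than the hindered ring carbinol and is displaced by angelate acting as the nucleophile, so the acid is never activated as an acyl donor and its Z geometry is retained.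

Compound list
1 | nerol, (2Z)-3,7-dimethylocta-2,6-dien-1-ol | OC/C=C(/C)CCC=C(C)C | starting material
2 | tert-butyl{[(2Z)-3,7-dimethylocta-2,6-dien-1-yl]oxy}dimethylsilane | CC(C)(C)[Si](C)(C)OC/C=C(/C)CCC=C(C)C | intermediate
3 | (2E,6Z)-8-[(tert-butyldimethylsilyl)oxy]-2,6-dimethylocta-2,6-dien-1-ol | CC(C)(C)[Si](C)(C)OC/C=C(/C)CC/C=C(\C)CO | intermediate
4 | (2E,6Z)-8-[(tert-butyldimethylsilyl)oxy]-2,6-dimethylocta-2,6-dienal | CC(C)(C)[Si](C)(C)OC/C=C(/C)CC/C=C(\C)C=O | intermediate
5 | racemic tert-butyl{[(2Z,6E)-3,7-dimethyl-7-(oxiran-2-yl)hepta-2,6-dien-1-yl]oxy}dimethylsilane | CC(C)(C)[Si](C)(C)OC/C=C(/C)CC/C=C(\C)C1CO1 | intermediate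
6 | tert-butyl({(2Z,6E)-3,7-dimethyl-7-[(2R)-oxiran-2-yl]hepta-2,6-dien-1-yl}oxy)dimethylsilane | CC(C)(C)[Si](C)(C)OC/C=C(/C)CC/C=C(\C)[C@@H]1CO1 | intermediate
7 | (−)-2,3-O-isopropylidene-D-erythronolactone, (3aR,6aR)-2,2-dimethyldihydrofuro[3,4-d][1,3]dioxol-4(3aH)-one | O=C1OC[C@H]2OC(C)(C)O[C@@H]12 | starting material
8 | 2,3-O-isopropylidene-D-erythrose, (3aR,6aR)-2,2-dimethyltetrahydrofuro[3,4-d][1,3]dioxol-4-ol (anomeric mixture) | OC1OC[C@H]2OC(C)(C)O[C@@H]12 | intermediate
9 | [(4R,5S)-5-ethynyl-2,2-dimethyl-1,3-dioxolan-4-yl]methanol | C#C[C@@H]1OC(C)(C)O[C@@H]1CO | intermediate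
10 | (4S,5S)-5-ethynyl-2,2-dimethyl-1,3-dioxolane-4-carbaldehyde | C#C[C@@H]1OC(C)(C)O[C@@H]1C=O | intermediate
11 | (4S,5R)-4-ethynyl-2,2-dimethyl-5-(2-methylprop-1-en-1-yl)-1,3-dioxolane | C#C[C@@H]1OC(C)(C)O[C@@H]1C=C(C)C | intermediate
12 | lithium acetylide of 11, lithium {[(4S,5R)-2,2-dimethyl-5-(2-methylprop-1-en-1-yl)-1,3-dioxolan-4-yl]ethynide} | [Li]C#C[C@@H]1OC(C)(C)O[C@@H]1C=C(C)C | intermediate
13 | lithium (4S,5E,9Z)-11-[(tert-butyldimethylsilyl)oxy]-1-[(4S,5R)-2,2-dimethyl-5-(2-methylprop-1-en-1-yl)-1,3-dioxolan-4-yl]-5,9-dimethylundeca-5,9-dien-1-yn-4-olate | CC(C)(C)[Si](C)(C)OC/C=C(/C)CC/C=C(\C)[C@H](CC#C[C@@H]1OC(C)(C)O[C@@H]1C=C(C)C)O[Li] | intermediate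
14 | (4S,5E,9Z)-11-[(tert-butyldimethylsilyl)oxy]-1-[(4S,5R)-2,2-dimethyl-5-(2-methylprop-1-en-1-yl)-1,3-dioxolan-4-yl]-5,9-dimethylundeca-5,9-dien-1-yn-4-yl acetate | CC(C)(C)[Si](C)(C)OC/C=C(/C)CC/C=C(\C)[C@H](CC#C[C@@H]1OC(C)(C)O[C@@H]1C=C(C)C)OC(C)=O | intermediate
15 | (2Z,6E,8S,12S,13R)-1,12,13-trihydroxy-3,7,15-trimethylhexadeca-2,6,14-trien-10-yn-8-yl acetate | OC/C=C(/C)CC/C=C(\C)[C@H](CC#C[C@H](O)[C@H](O)C=C(C)C)OC(C)=O | intermediate
16 | (3S,4E,8Z)-10-hydroxy-1-[(3E,4S,5R)-4-hydroxy-5-(2-methylprop-1-en-1-yl)-2-oxooxolan-3-ylidene]-4,8-dimethyldeca-4,8-dien-3-yl acetate | OC/C=C(/C)CC/C=C(\C)[C@H](C/C=C1/C(=O)O[C@H](C=C(C)C)[C@H]1O)OC(C)=O | intermediate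
17 | angelic acid, (2Z)-2-methylbut-2-enoic acid | C/C=C(/C)C(=O)O | starting material
18 | (2Z,6E,8S)-8-(acetyloxy)-10-[(3E,4S,5R)-4-hydroxy-5-(2-methylprop-1-en-1-yl)-2-oxooxolan-3-ylidene]-3,7-dimethyldeca-2,6-dien-1-yl (2Z)-2-methylbut-2-enoate | C/C=C(/C)C(=O)OC/C=C(/C)CC/C=C(\C)[C@H](C/C=C1/C(=O)O[C@H](C=C(C)C)[C@H]1O)OC(C)=O | target

Total step count: 13 (steps 1–5 oxirane fragment, steps 6–9 alkyne fragment, steps 10–13 union and endgame).
Longest linear sequence: 9 steps (1–5 and 10–13, from nerol).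

Steps most likely to fail

Step 10 (key step). Attack of the acetylide at the allylic oxirane carbon, base-induced isomerisation of the alkenyl oxirane, or sluggish opening without a Lewis acid may erode the coupling. The fallback replaces the oxirane by a primary triflate with the C8 oxygen silylated, so that only one electrophilic carbon is offered. It sets out from racemic 5: the hydrolytic kinetic resolution run with the (S,S)-catalyst and 0.45 equiv of water should give the (R)-diol F1. One-pot treatment with Tf2O/2,6-lutidine at −78 °C and then TESOTf should give the triflate F2. Acetylide 12 displaces the triflate at −78 °C in THF/DMPU to give the coupled TES ether F3. PPTS in MeOH at 0 °C removes the TES group in the presence of the primary TBS ether and the acetonide to give the coupled alcohol F4. Ac2O/DMAP/pyridine then returns to the route at 14.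

Step 12. Hydropalladation with the wrong regiochemistry, Pd–H isomerisation of the trisubstituted alkenes, or ionisation of the allylic acetate may divert the cyclocarbonylation. The fallback builds the lactone through a defined vinyl iodide, from 15 back to 16. Mo(CO)3(CNt-Bu)3-catalysed syn-hydrostannation with Bu3SnH, tin going to the alkyne carbon next to the propargylic hydroxyl, should give the vinylstannane F5. Iodine in CH2Cl2 at 0 °C exchanges tin for iodine with retention to give the vinyl iodide F6. Carbonylative lactonisation (PdCl2(PPh3)2, CO 1 atm, Et3N, THF) closes the ring through the C13 hydroxyl and rejoins the route at 16.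

Step 13. Esterification at the ring hydroxyl, SN2′ substitution of the allylic oxyphosphonium, or Z-to-E drift of the angelate may lower selectivity at the last step. The fallback installs the angelate before the lactone, when O1 is the only free hydroxyl. It sets out from 14: HF·pyridine in THF/pyridine at 0 °C removes the silyl ether to give the primary alcohol F7. Angelic acid 17 is coupled through its 2,4,6-trichlorobenzoyl mixed anhydride (Et3N, toluene, no DMAP) to give the angelate F8. AcOH–H2O–THF cleaves the acetonide to the diol F9, and the cyclocarbonylation of step 12 then gives 18 directly.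

Further compounds
F1 | step 10 | (2R,3E,7Z)-9-[(tert-butyldimethylsilyl)oxy]-3,7-dimethylnona-3,7-diene-1,2-diol | CC(C)(C)[Si](C)(C)OC/C=C(/C)CC/C=C(\C)[C@@H](O)CO
F2 | step 10 | (2R,3E,7Z)-9-[(tert-butyldimethylsilyl)oxy]-3,7-dimethyl-2-[(triethylsilyl)oxy]nona-3,7-dien-1-yl trifluoromethanesulfonate | CC(C)(C)[Si](C)(C)OC/C=C(/C)CC/C=C(\C)[C@@H](O[Si](CC)(CC)CC)COS(=O)(=O)C(F)(F)F
F3 | step 10 | {[(4S,5E,9Z)-11-[(tert-butyldimethylsilyl)oxy]-1-[(4S,5R)-2,2-dimethyl-5-(2-methylprop-1-en-1-yl)-1,3-dioxolan-4-yl]-5,9-dimethylundeca-5,9-dien-1-yn-4-yl]oxy}triethylsilane | CC(C)(C)[Si](C)(C)OC/C=C(/C)CC/C=C(\C)[C@H](CC#C[C@@H]1OC(C)(C)O[C@@H]1C=C(C)C)O[Si](CC)(CC)CC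
F4 | step 10 | (4S,5E,9Z)-11-[(tert-butyldimethylsilyl)oxy]-1-[(4S,5R)-2,2-dimethyl-5-(2-methylprop-1-en-1-yl)-1,3-dioxolan-4-yl]-5,9-dimethylundeca-5,9-dien-1-yn-4-ol | CC(C)(C)[Si](C)(C)OC/C=C(/C)CC/C=C(\C)[C@H](CC#C[C@@H]1OC(C)(C)O[C@@H]1C=C(C)C)O
F5 | step 12 | (2Z,6E,8S,10E,12R,13R)-1,12,13-trihydroxy-3,7,15-trimethyl-11-(tributylstannyl)hexadeca-2,6,10,14-tetraen-8-yl acetate | OC/C=C(/C)CC/C=C(\C)[C@H](C/C=C(/[Sn](CCCC)(CCCC)CCCC)[C@H](O)[C@H](O)C=C(C)C)OC(C)=O
F6 | step 12 | (2Z,6E,8S,10E,12R,13R)-1,12,13-trihydroxy-11-iodo-3,7,15-trimethylhexadeca-2,6,10,14-tetraen-8-yl acetate | OC/C=C(/C)CC/C=C(\C)[C@H](C/C=C(/I)[C@H](O)[C@H](O)C=C(C)C)OC(C)=O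
F7 | step 13 | (4S,5E,9Z)-1-[(4S,5R)-2,2-dimethyl-5-(2-methylprop-1-en-1-yl)-1,3-dioxolan-4-yl]-11-hydroxy-5,9-dimethylundeca-5,9-dien-1-yn-4-yl acetate | OC/C=C(/C)CC/C=C(\C)[C@H](CC#C[C@@H]1OC(C)(C)O[C@@H]1C=C(C)C)OC(C)=O
F8 | step 13 | (2Z,6E,8S)-8-(acetyloxy)-11-[(4S,5R)-2,2-dimethyl-5-(2-methylprop-1-en-1-yl)-1,3-dioxolan-4-yl]-3,7-dimethylundeca-2,6-dien-10-yn-1-yl (2Z)-2-methylbut-2-enoate | C/C=C(/C)C(=O)OC/C=C(/C)CC/C=C(\C)[C@H](CC#C[C@@H]1OC(C)(C)O[C@@H]1C=C(C)C)OC(C)=O
F9 | step 13 | (2Z,6E,8S,12S,13R)-8-(acetyloxy)-12,13-dihydroxy-3,7,15-trimethylhexadeca-2,6,14-trien-10-yn-1-yl (2Z)-2-methylbut-2-enoate | C/C=C(/C)C(=O)OC/C=C(/C)CC/C=C(\C)[C@H](CC#C[C@H](O)[C@H](O)C=C(C)C)OC(C)=O
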